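## Structural features

The target is a ten-membered carbocycle of the germacrane type. Counting from the allylic acetoxy carbon, C1 is followed by the trisubstituted C2=C3 olefin (methyl on C3), the C4–C5 ethano unit, the C6=C7 olefin that carries the carboxyl carbon C14, C8, the second acetoxy carbon C9, and the isopropyl-bearing C10 (C11 methine), which closes back to C1. In both ring olefins the ring carbons are cis: C1/C4 across C2=C3 (descriptor Z) and C5/C8 across C6=C7 (descriptor E only because C14 outranks C8). The stereocentres C9, C10 and C1 are contiguous (9R,10S,1R). The C1 oxygen and the isopropyl group are cis, and the C9 oxygen is trans to both. Fragile features are the ionisable allylic acetate at C1, two acetates that exclude late basic or hydridic steps, a 1,5-diene in a medium ring (acid-induced transannular cyclisation, thermal Cope shift), and the 1,4-relationship of O9 and C14, which closes a five-membered lactol or lactone whenever O9 is free and C14 is an aldehyde or acid. The real difficulty is to form a strained ten-membered ring while setting a stereotriad on it and two olefin geometries in it. The feature exploited is the C1 carbinol next to branched C10: if the isopropyl group is read as a hydrogenated isopropenyl group (C11=C12), C1(OH)–C10–C11=C12 is the homoallylic-alcohol retron of a [2,3]-Wittig shift, and placing the C1 oxygen between C1 and C12 turns the carbocycle into an unstrained thirteen-membered bis-allylic ether.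

## Logic of the disconnections

29 ⇒ 28 ⇒ 27 ⇒ 26. No skeletal bond is cut; the C14 oxidation level is taken back from acid to aldehyde to alcohol to silyl ether. A free acid cannot pass through organolithium chemistry, so C14 is carried as a protected allylic alcohol. The gain is that the acid/acetate array shrinks to one masked hydroxyl. The demand is that O9 is already acetylated when C14 is unmasked, and that the oxidations spare two trisubstituted olefins and two acetates.

26 ⇒ 25 ⇒ 24 ⇒ 23. The C11/C12 saturation and both acetyl C–O bonds are removed. Reading isopropyl as isopropenyl exposes the homoallylic alcohol at C1/C10, and both acetates can be installed in one operation on diol 24. The demand is hydrogenation of a 1,1-disubstituted olefin beside two trisubstituted ones, and removal of the O9 silyl group while the O14 silyl group stays.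

23 ⇒ 21. The C1–C10 bond is cut and O is reconnected to C12. This removes the strained ring and two stereocentres at once and leaves one stereocentre (C9) and three olefins of defined geometry in a thirteen-membered ether. The forward step needs lithiation at C1 (not C12 or C14), a Z C10=C11 olefin for the cis C1/C10 relationship, and control of the C10 face by C9. For that reason O9 carries a small, non-coordinating triethylsilyl group and O14 a bulky triisopropylsilyl group that shields the C14 methylene.

21 ⇒ 20. The O–C12 ether bond is cut, giving a C1 alkoxide and a C12 allylic chloride. The alkoxide is put on C1 because an alkoxide on C12 would sit cis to the O9 silyl ether across the Z olefin and invite oxygen-to-oxygen silyl transfer. The gain is an open chain. The demand is high dilution and a C1 hydroxyl that can be unmasked last without acid or fluoride, hence a 4-methoxybenzyl ether on O1.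

20 ⇒ 19 ⇒ 18 ⇒ 17 ⇒ 15 + 16. The C10=C11 bond is cut. A Z-trisubstituted allylic unit next to an oxygenated stereocentre is the retron of a Z-selective phosphonate olefination of an α-silyloxy aldehyde. Three carbons leave as commercial 16. The demand is Z selectivity without epimerisation at C9.

15 ⇒ 14 ⇒ 13 ⇒ 12 ⇒ 11 ⇒ 10. No skeletal bond is cut; O9 and C14 are tied back into a five-membered lactone. This reduces the C6=C7 geometry problem to that of an exocyclic alkylidene lactone. The demand is differentiation of three hydroxyls: the primary allylic one (triisopropylsilyl), the secondary one (triethylsilyl), and the primary C10 one. O10 is carried as a trityl ether so that O1 can keep its 4-methoxybenzyl group to the end; it is then exposed through a bis-silyl ether that is oxidised selectively.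

10 ⇒ 9 + 5. The C6=C7 bond is cut (Horner–Wadsworth–Emmons). The union is convergent and central, and the E alkylidene lactone has C5 syn to C8 as the ring requires. The demand is E selectivity under a base mild enough for an enolisable aldehyde.

9 ⇒ 6 + 7. The C7–C8 bond and the lactone C–O bond are cut. The C9 stereocentre is bought with 6, and C14 and the phosphonate arrive with 7. The demand is attack at the unsubstituted epoxide carbon and lactonisation rather than phosphoryl transfer.

5 ⇒ 4 ⇒ 2 ⇒ 1. The terminal olefin of the terpene chain is cleaved. 1 supplies C1–C6, the C3 methyl and the Z C2=C3 geometry ready-made. The demand is site-selective functionalisation of the distal olefin.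

## Other disconnections considered

Alternative 1: The cut is the C4–C5 ring bond together with reconnection of C2 to C7. This folds the ring back into cyclohexanol A1: a tertiary C7 carbinol bearing the C6=C5 vinyl group, cis to an isopropenyl group C3(Me)=C4 on C2, with C1, C10, C9 and C8 completing the six-membered ring. Forward, KH and 18-crown-6 would form the potassium alkoxide of A1, and the anionic oxy-Cope [3,3] shift would expand the ring by four atoms to cyclodecenone A2 after protonation of the C6=C7 enolate.
- In its favour: the C1/C9/C10 triad would be assembled on a six-membered ring, where relative configuration follows from chair preferences. Here the alternative is better than the chosen plan, which creates C1 and C10 together on a mobile thirteen-membered ring.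
- Also better: only one alkoxide can form, so there is no regiochemical question of deprotonation.
- Equal: the cis alkenyl groups are expected to translate into the cis C2=C3 olefin, which the chosen plan takes from 1.
- Against: A2 has neither C14 nor the C6=C7 olefin. The C7 ketone, flanked by two methylene groups, would have to be converted regio- and geometry-selectively into an enol derivative and carbonylated.
- Against: A2 is a β-silyloxy ketone (O9 is β to C7) formed under strongly basic conditions, so enolate equilibration toward C8 could expel the C9 oxygen.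
- Against: A1 has five contiguous stereocentres, two of which (C2, C7) are consumed in the key step.
- Comparison: on mechanism the two plans are equals, since both use an anion-accelerated sigmatropic shift and avoid an end-to-end medium-ring closure. In step economy the alternative is expected to be longer, because both the synthesis of A1 and the late introduction of C14 cost steps.

Alternative 2: The cut reconnects C1 and C7 across the ring, giving hydroazulenol mesylate A3 (five-membered ring C1, C7, C8, C9, C10; seven-membered ring C1 to C7; tertiary alcohol on C1, tert-butyl ester on C7, mesylate on C6). Forward, a base such as KOt-Bu would form the C1 alkoxide, and Grob fragmentation of the C1–C7 bond anti-periplanar to the C6–O bond would give enone ester A4.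
- In its favour: the C6=C7 geometry follows stereospecifically from the configurations at C6 and C7. This is at least the equal of, and probably better than, the phosphonate olefination of step 5.
- Better: C14 arrives at the acid oxidation level, so steps 20 to 22 would not be needed.
- Better: a ring bond is broken rather than formed, so no high dilution is required.
- Against: A3 has two adjacent fully substituted carbons (C1, C7) and five stereocentres, three of which are destroyed in the key step.
- Against: the C1 stereocentre, which the chosen plan sets in its key step, would have to be made afterwards by 1,2-reduction of a flexible ten-membered Z-enone from the correct face, with little to guide it.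
- Against: the tert-butyl ester would have to be cleaved by acid beside an allylic acetate and a transannularly reactive diene, or exchanged earlier.
- Comparison: on mechanism the fragmentation is as dependable as the [2,3] shift. On structure it leaves more stereochemistry to solve after the key step. In step economy the bicyclic precursor is expected to make the route at least as long.

Alternative 3: The cut is the C8–C9 bond, with the C6=C7 olefin transposed to C7=C8 and boron placed on C6, giving open-chain aldehyde boronate A5. Forward, warming A5 at high dilution would let the pinacol allylboronate add to the C9 aldehyde through a chair-like six-membered transition state. This would form C8–C9, shift the olefin to C6=C7, and close the ring to alcohol A6.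
- In its favour: the conditions are neutral and tolerate every functional group, which is better than the strongly basic key step of the chosen plan.
- Better: the isopropyl group is present from the start, so the selective hydrogenation of step 19 is not needed.
- Equal: C1 and C10 would be set by established open-chain methods, and A6 is as close to the target as 23 is.
- Against: the ring is closed end to end at the ten-membered stage, where transannular strain and entropy oppose cyclisation. The chosen plan closes an unstrained thirteen-membered ether and lets a sigmatropic shift make the medium ring.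
- Against: the secondary α-substituted allylboronate of A5 must be a single C6 epimer and can undergo 1,3-borotropic shift, after which addition through C6 would close an eight-membered ring.
- Against: the aldehyde of A5 is α-branched and β-silyloxy, so epimerisation at C10 or elimination of the C1 oxygen is a threat.
- Against: transfer of configuration from C6 to C9 through a chair embedded in a forming medium ring has little close analogy.
- Comparison: allylboration is the more predictable bond-forming event in open chains but the less predictable one at this ring size. In step economy the two plans are expected to be about equal.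

Key step: step 16

Assumption: atom labels C1–C14 follow the ring numbering of 29 (C1 allylic acetoxy carbon, C14 carboxyl carbon); 3, 4, 8 and 9 are used as stereoisomer mixtures at centres that are destroyed later; the C10 descriptor changes from R in 23 to S from 24 onward only through a change of CIP priorities, not through inversion.

Step 1
Reactants: 1 nerol, (2Z)-3,7-dimethylocta-2,6-dien-1-ol
Product: 2 neryl 4-methoxybenzyl ether, 1-({[(2Z)-3,7-dimethylocta-2,6-dien-1-yl]oxy}methyl)-4-methoxybenzene
Conditions: NaH, 4-methoxybenzyl chloride, THF/DMF, 0 °C to rt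
Reagents that add atoms: 4-methoxybenzyl chloride, COc1ccc(CCl)cc1
Why: Williamson etherification of the primary allylic alkoxide; the 4-methoxybenzyl ether survives bases, hydrides and silylations and can later be removed by DDQ without acid or fluoride.

Step 2
Reactants: 2 neryl 4-methoxybenzyl ether
Product: 4 3-{(3Z)-5-[(4-methoxybenzyl)oxy]-3-methylpent-3-en-1-yl}-2,2-dimethyloxirane (racemic), via bromohydrin 3 (not isolated)
Conditions: NBS, THF/H2O 4:1, 0 °C; then K2CO3, MeOH, rt
Reagents that add atoms: water, O; N-bromosuccinimide, O=C1CCC(=O)N1Br (its bromine is present in 3 only)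
Why: Electrophilic bromohydrin formation selects the electron-rich terminal olefin (C2=C3 is deactivated by the allylic oxygen) and base closes 3 to the epoxide; the new centre is irrelevant because it is cleaved in step 3.

Step 3
Reactants: 4 racemic epoxide
Product: 5 (4Z)-6-[(4-methoxybenzyl)oxy]-4-methylhex-4-enal
Conditions: HIO4·2H2O, THF/Et2O, 0 °C
Reagents that add atoms: none
Why: Periodic acid opens the epoxide and cleaves the resulting glycol (Malaprade-type cleavage) to the C6 aldehyde and acetone; the Z C2=C3 olefin of 1 is untouched.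

Step 4
Reactants: 6 (R)-trityl glycidyl ether, (2R)-2-[(trityloxy)methyl]oxirane; 7 triethyl phosphonoacetate
Product: 9 diethyl {(5R)-2-oxo-5-[(trityloxy)methyl]oxolan-3-yl}phosphonate, via hydroxy phosphonoester 8 (not isolated)
Conditions: NaOEt (1.1 equiv), EtOH/THF, 70 °C; AcOH
Reagents that add atoms: none
Why: The sodium salt of 7 opens the epoxide at its unsubstituted carbon (SN2, forming C7–C8) and the alkoxide of 8 lactonises onto the ethyl ester; the protic medium disfavours phosphoryl transfer to a cyclopropane. The C9 configuration (R) comes unchanged from 6.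

Step 5
Reactants: 9 phosphonolactone; 5 (4Z)-6-[(4-methoxybenzyl)oxy]-4-methylhex-4-enal
Product: 10 (3E,5R)-3-{(4Z)-6-[(4-methoxybenzyl)oxy]-4-methylhex-4-en-1-ylidene}-5-[(trityloxy)methyl]oxolan-2-one
Conditions: LiCl, DBU, MeCN, 0 °C to rt
Reagents that add atoms: none
Why: Horner–Wadsworth–Emmons olefination under Masamune–Roush conditions; the equilibrating lithium conditions should favour the E alkylidene lactone, with C5 anti to the carbonyl and syn to the ring methylene C8, which is the geometry the ten-membered ring needs.

Step 6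
Reactants: 10 alkylidene lactone
Product: 11 (2R,4E,8Z)-4-(hydroxymethyl)-10-[(4-methoxybenzyl)oxy]-8-methyl-1-(trityloxy)deca-4,8-dien-2-ol
Conditions: i-Bu2AlH (4 equiv), CH2Cl2, −78 to 0 °C; aq. potassium sodium tartrate
Reagents that add atoms: none
Why: Exhaustive 1,2-reduction of the unsaturated lactone carbonyl by the aluminium hydride gives the C14 allylic alcohol and the C9 secondary alcohol; olefins and ethers are untouched.

Step 7
Reactants: 11 diol
Product: 12 (2R,4E,8Z)-10-[(4-methoxybenzyl)oxy]-8-methyl-4-{[(triisopropylsilyl)oxy]methyl}-1-(trityloxy)deca-4,8-dien-2-ol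
Conditions: i-Pr3SiCl (1.1 equiv), imidazole, CH2Cl2, 0 °C
Reagents that add atoms: chlorotriisopropylsilane, CC(C)[Si](Cl)(C(C)C)C(C)C
Why: Silylation with the bulky chlorosilane is selective for the primary allylic C14 hydroxyl over the hindered secondary C9 hydroxyl.

Step 8
Reactants: 12 trityl ether
Product: 13 (2R,4E,8Z)-10-[(4-methoxybenzyl)oxy]-8-methyl-4-{[(triisopropylsilyl)oxy]methyl}deca-4,8-diene-1,2-diol
Conditions: TsOH·H2O (0.1 equiv), MeOH/CH2Cl2 1:1, 0 °C
Reagents that add atoms: none
Why: Acid-catalysed methanolysis of the trityl ether (SN1 through the trityl cation) at 0 °C should leave the primary triisopropylsilyl ether and the 4-methoxybenzyl ether intact.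

Step 9
Reactants: 13 1,2-diol
Product: 14 (2R,4E,8Z)-10-[(4-methoxybenzyl)oxy]-8-methyl-1,2-bis[(triethylsilyl)oxy]-4-{[(triisopropylsilyl)oxy]methyl}deca-4,8-diene
Conditions: Et3SiCl (2.5 equiv), imidazole, DMAP (cat.), CH2Cl2, 0 °C to rt
Reagents that add atoms: chlorotriethylsilane, CC[Si](Cl)(CC)CC
Why: Routine silylation of both hydroxyls; the primary triethylsilyl ether serves only as the handle for step 10, the secondary one is the O9 protecting group of the key step.

Step 10
Reactants: 14 bis(triethylsilyl) ether
Product: 15 (2R,4E,8Z)-10-[(4-methoxybenzyl)oxy]-8-methyl-2-[(triethylsilyl)oxy]-4-{[(triisopropylsilyl)oxy]methyl}deca-4,8-dienal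
Conditions: (COCl)2 (4 equiv), DMSO (8 equiv), CH2Cl2, −78 to −35 °C; Et3N, −78 to 0 °C
Reagents that add atoms: none
Why: Under Swern conditions a primary triethylsilyl ether is cleaved and oxidised to the aldehyde in one operation, whereas secondary triethylsilyl and triisopropylsilyl ethers are inert; low temperature protects the C9 centre from epimerisation.

Step 11
Reactants: 15 α-silyloxy aldehyde; 16 methyl 2-[bis(2,2,2-trifluoroethoxy)phosphoryl]propanoate
Product: 17 methyl (2Z,4R,6E,10Z)-12-[(4-methoxybenzyl)oxy]-2,10-dimethyl-4-[(triethylsilyl)oxy]-6-{[(triisopropylsilyl)oxy]methyl}dodeca-2,6,10-trienoate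
Conditions: 16, KN(SiMe3)2, 18-crown-6, THF, −78 °C; then 15
Reagents that add atoms: none
Why: Still–Gennari olefination: the trifluoroethyl phosphonate with a dissociated potassium counter-ion eliminates under kinetic control to the Z enoate, so C9 and C12 end cis across C10=C11; −78 °C preserves the α-silyloxy centre.

Step 12
Reactants: 17 Z enoate
Product: 18 (2Z,4R,6E,10Z)-12-[(4-methoxybenzyl)oxy]-2,10-dimethyl-4-[(triethylsilyl)oxy]-6-{[(triisopropylsilyl)oxy]methyl}dodeca-2,6,10-trien-1-ol
Conditions: i-Bu2AlH (2.5 equiv), CH2Cl2, −78 °C; aq. potassium sodium tartrate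
Reagents that add atoms: none
Why: 1,2-Reduction of the enoate to the allylic alcohol with retention of the Z geometry; silyl and 4-methoxybenzyl ethers are stable.

Step 13
Reactants: 18 allylic alcohol
Product: 19 1-({[(2Z,6E,9R,10Z)-12-chloro-3,11-dimethyl-9-[(triethylsilyl)oxy]-7-{[(triisopropylsilyl)oxy]methyl}dodeca-2,6,10-trien-1-yl]oxy}methyl)-4-methoxybenzene
Conditions: NCS, Me2S, CH2Cl2, −20 to 0 °C
Reagents that add atoms: N-chlorosuccinimide, O=C1CCC(=O)N1Cl
Why: Corey–Kim chlorination activates the hydroxyl under neutral conditions and chloride displaces it by SN2, without allylic transposition or loss of the triethylsilyl group.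

Step 14
Reactants: 19 allylic chloride
Product: 20 (2Z,6E,9R,10Z)-12-chloro-3,11-dimethyl-9-[(triethylsilyl)oxy]-7-{[(triisopropylsilyl)oxy]methyl}dodeca-2,6,10-trien-1-ol
Conditions: DDQ, CH2Cl2/pH 7 phosphate buffer 10:1, 0 °C
Reagents that add atoms: none
Why: Oxidative cleavage of the 4-methoxybenzyl ether by DDQ in buffered medium frees the C1 hydroxyl; silyl ethers and the allylic chloride are inert.

Step 15
Reactants: 20 hydroxy chloride
Product: 21 (3Z,5R,7E,11Z)-3,11-dimethyl-5-[(triethylsilyl)oxy]-7-{[(triisopropylsilyl)oxy]methyl}-1-oxacyclotrideca-3,7,11-triene (ether oxygen between C1 and C12)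
Conditions: NaH, 15-crown-5 (cat.), THF, 0.003 M, slow addition, 40 °C
Reagents that add atoms: none
Why: Intramolecular Williamson etherification (SN2 at the primary allylic C12) under high dilution closes the thirteen-membered ring; the alkoxide sits on C1, remote from both silyl ethers, so no oxygen-to-oxygen silyl shift can compete, and three cis ring olefins pre-organise the chain.

Step 16
Reactants: 21 thirteen-membered bis-allylic ether
Product: 23 (1R,2Z,6E,9R,10R)-3-methyl-10-(prop-1-en-2-yl)-9-[(triethylsilyl)oxy]-7-{[(triisopropylsilyl)oxy]methyl}cyclodeca-2,6-dien-1-ol, via C1-lithiated ether 22 (not isolated)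
Conditions: n-BuLi (2 equiv), THF, −78 to −30 °C; aq. NH4Cl, −78 °C
Reagents that add atoms: none
Why: n-BuLi removes one C1 proton (α to oxygen and allylic to C2=C3) to give 22, whose carbanion attacks C10 on the face of the allyl unit from which the O–C12 bond departs, through a five-membered envelope transition state (C1, O, C12, C11, C10); this suprafacial [2,3]-sigmatropic Wittig shift is the known ring contraction of macrocyclic bis-allylic ethers. The ten-membered ring is closed transannularly inside the thirteen-membered ring, as a contraction by three atoms (O, C12 and C11 leave the ring as the alkoxide oxygen and the isopropenyl group), so no end-to-end medium-ring cyclisation is needed. Relative configuration at C1/C10: with the Z C10=C11 olefin and the C2 vinyl substituent exo on the envelope, the syn (erythro-type) product results, which on the ring places the C1 oxygen and the isopropenyl group cis. Absolute sense: allylic 1,3-strain across the Z olefin holds the C9–H bond in the olefin plane toward C12, so the silyloxy group and C8 lie on opposite faces, and the carbanion should add anti to the C9–O bond, on the face carrying the C8 tether, which places the isopropenyl group trans to the C9 oxygen. The step needs deprotonation at C1 and not at C12 or C14: C1 is the unhindered methylene beside a CH= carbon, C12 lies between the methyl-bearing C11 and the silyloxy-substituted C9, and the bulky triisopropylsilyl group shields C14; macrocyclic bis-allylic ethers with the same substitution on their two arms react in this sense, but the selectivity is not guaranteed here. The reaction is quenched cold so that the lithium salt of 23, a 1,5-dien-3-olate, cannot go on to an oxy-Cope shift.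

Step 17
Reactants: 23 ring-contracted alcohol
Product: 24 (1R,2Z,6E,9R,10S)-3-methyl-10-(prop-1-en-2-yl)-7-{[(triisopropylsilyl)oxy]methyl}cyclodeca-2,6-diene-1,9-diol
Conditions: PPTS (0.2 equiv), MeOH/CH2Cl2, 0 °C to rt
Reagents that add atoms: none
Why: Mild acid-catalysed methanolysis removes the triethylsilyl group (whether it sits on O9 or has shifted to O1 during the anionic step) but not the primary triisopropylsilyl ether; PPTS is too weak to ionise the allylic alcohol or start a transannular cyclisation.

Step 18
Reactants: 24 diol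
Product: 25 (1R,2Z,6E,9R,10S)-3-methyl-10-(prop-1-en-2-yl)-7-{[(triisopropylsilyl)oxy]methyl}cyclodeca-2,6-diene-1,9-diyl diacetate
Conditions: Ac2O, pyridine, DMAP (cat.), CH2Cl2, rt
Reagents that add atoms: acetic anhydride, CC(=O)OC(C)=O
Why: DMAP-catalysed acylation installs both acetates in one operation; acetylating O9 before C14 is unmasked prevents later lactol or lactone formation between O9 and C14.

Step 19
Reactants: 25 diacetate
Product: 26 (1R,2Z,6E,9R,10S)-3-methyl-10-(propan-2-yl)-7-{[(triisopropylsilyl)oxy]methyl}cyclodeca-2,6-diene-1,9-diyl diacetate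
Conditions: H2 (1–3 atm), RhCl(PPh3)3 (10 mol %), benzene/EtOH, rt
Reagents that add atoms: none
Why: Homogeneous hydrogenation with the rhodium chloride–phosphine catalyst reduces the 1,1-disubstituted isopropenyl olefin and should leave the two trisubstituted ring olefins and the allylic acetate; no stereocentre is created.

Step 20
Reactants: 26 silyl ether
Product: 27 (1R,2Z,6E,9R,10S)-7-(hydroxymethyl)-3-methyl-10-(propan-2-yl)cyclodeca-2,6-diene-1,9-diyl diacetate
Conditions: HF·pyridine, pyridine, THF, 0 °C to rt
Reagents that add atoms: none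
Why: Buffered fluoride-mediated cleavage of the primary silyl ether avoids the basic conditions that would hydrolyse or shift the acetates.

Step 21
Reactants: 27 allylic alcohol
Product: 28 (1R,2Z,6E,9R,10S)-7-formyl-3-methyl-10-(propan-2-yl)cyclodeca-2,6-diene-1,9-diyl diacetate
Conditions: MnO2 (excess), CH2Cl2, rt
Reagents that add atoms: none
Why: MnO2 oxidises only the primary allylic alcohol to the enal; the ring holds the C6=C7 geometry.

Step 22
Reactants: 28 enal
Product: 29 (1E,5Z,7R,8S,9R)-7,9-bis(acetyloxy)-5-methyl-8-(propan-2-yl)cyclodeca-1,5-diene-1-carboxylic acid (route numbering: 1R,9R,10S; C14 acid on C7)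
Conditions: NaClO2, NaH2PO4, 2-methylbut-2-ene, t-BuOH/H2O, 0 °C to rt
Reagents that add atoms: sodium chlorite, [Na+].[O-]Cl=O
Why: Pinnick oxidation converts the enal into the acid under buffered conditions; the scavenger protects the ring olefins from hypochlorous acid, and the acetates and stereocentres are untouched.

## Compound list

1 | nerol, (2Z)-3,7-dimethylocta-2,6-dien-1-ol | OC/C=C(/C)CCC=C(C)C | starting material
2 | neryl 4-methoxybenzyl ether, 1-({[(2Z)-3,7-dimethylocta-2,6-dien-1-yl]oxy}methyl)-4-methoxybenzene | COc1ccc(COC/C=C(/C)CCC=C(C)C)cc1 | intermediate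
3 | (6Z)-3-bromo-8-[(4-methoxybenzyl)oxy]-2,6-dimethyloct-6-en-2-ol (racemic bromohydrin, not isolated) | COc1ccc(COC/C=C(/C)CCC(Br)C(C)(C)O)cc1 | intermediate
4 | 3-{(3Z)-5-[(4-methoxybenzyl)oxy]-3-methylpent-3-en-1-yl}-2,2-dimethyloxirane (racemic) | COc1ccc(COC/C=C(/C)CCC2OC2(C)C)cc1 | intermediate
5 | (4Z)-6-[(4-methoxybenzyl)oxy]-4-methylhex-4-enal | COc1ccc(COC/C=C(/C)CCC=O)cc1 | intermediate
6 | (R)-trityl glycidyl ether, (2R)-2-[(trityloxy)methyl]oxirane | C1O[C@H]1COC(c2ccccc2)(c2ccccc2)c2ccccc2 | starting material
7 | triethyl phosphonoacetate | CCOC(=O)CP(=O)(OCC)OCC | starting material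
8 | ethyl (4R)-2-(diethoxyphosphoryl)-4-hydroxy-5-(trityloxy)pentanoate (sodium alkoxide in the flask, C2 epimers, not isolated) | CCOC(=O)C(C[C@@H](O)COC(c1ccccc1)(c1ccccc1)c1ccccc1)P(=O)(OCC)OCC | intermediate
9 | diethyl {(5R)-2-oxo-5-[(trityloxy)methyl]oxolan-3-yl}phosphonate (C3 epimers) | CCOP(=O)(OCC)C1C[C@H](COC(c2ccccc2)(c2ccccc2)c2ccccc2)OC1=O | intermediate
10 | (3E,5R)-3-{(4Z)-6-[(4-methoxybenzyl)oxy]-4-methylhex-4-en-1-ylidene}-5-[(trityloxy)methyl]oxolan-2-one | COc1ccc(COC/C=C(/C)CC/C=C2\C[C@H](COC(c3ccccc3)(c3ccccc3)c3ccccc3)OC2=O)cc1 | intermediate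
11 | (2R,4E,8Z)-4-(hydroxymethyl)-10-[(4-methoxybenzyl)oxy]-8-methyl-1-(trityloxy)deca-4,8-dien-2-ol | COc1ccc(COC/C=C(/C)CC/C=C(/CO)C[C@@H](O)COC(c2ccccc2)(c2ccccc2)c2ccccc2)cc1 | intermediate
12 | (2R,4E,8Z)-10-[(4-methoxybenzyl)oxy]-8-methyl-4-{[(triisopropylsilyl)oxy]methyl}-1-(trityloxy)deca-4,8-dien-2-ol | COc1ccc(COC/C=C(/C)CC/C=C(/CO[Si](C(C)C)(C(C)C)C(C)C)C[C@@H](O)COC(c2ccccc2)(c2ccccc2)c2ccccc2)cc1 | intermediate
13 | (2R,4E,8Z)-10-[(4-methoxybenzyl)oxy]-8-methyl-4-{[(triisopropylsilyl)oxy]methyl}deca-4,8-diene-1,2-diol | COc1ccc(COC/C=C(/C)CC/C=C(/CO[Si](C(C)C)(C(C)C)C(C)C)C[C@@H](O)CO)cc1 | intermediate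
14 | (2R,4E,8Z)-10-[(4-methoxybenzyl)oxy]-8-methyl-1,2-bis[(triethylsilyl)oxy]-4-{[(triisopropylsilyl)oxy]methyl}deca-4,8-diene | COc1ccc(COC/C=C(/C)CC/C=C(/CO[Si](C(C)C)(C(C)C)C(C)C)C[C@@H](O[Si](CC)(CC)CC)CO[Si](CC)(CC)CC)cc1 | intermediate
15 | (2R,4E,8Z)-10-[(4-methoxybenzyl)oxy]-8-methyl-2-[(triethylsilyl)oxy]-4-{[(triisopropylsilyl)oxy]methyl}deca-4,8-dienal | COc1ccc(COC/C=C(/C)CC/C=C(/CO[Si](C(C)C)(C(C)C)C(C)C)C[C@@H](O[Si](CC)(CC)CC)C=O)cc1 | intermediate
16 | methyl 2-[bis(2,2,2-trifluoroethoxy)phosphoryl]propanoate | COC(=O)C(C)P(=O)(OCC(F)(F)F)OCC(F)(F)F | starting material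
17 | methyl (2Z,4R,6E,10Z)-12-[(4-methoxybenzyl)oxy]-2,10-dimethyl-4-[(triethylsilyl)oxy]-6-{[(triisopropylsilyl)oxy]methyl}dodeca-2,6,10-trienoate | COc1ccc(COC/C=C(/C)CC/C=C(/CO[Si](C(C)C)(C(C)C)C(C)C)C[C@@H](O[Si](CC)(CC)CC)/C=C(/C)C(=O)OC)cc1 | intermediate
18 | (2Z,4R,6E,10Z)-12-[(4-methoxybenzyl)oxy]-2,10-dimethyl-4-[(triethylsilyl)oxy]-6-{[(triisopropylsilyl)oxy]methyl}dodeca-2,6,10-trien-1-ol | COc1ccc(COC/C=C(/C)CC/C=C(/CO[Si](C(C)C)(C(C)C)C(C)C)C[C@@H](O[Si](CC)(CC)CC)/C=C(/C)CO)cc1 | intermediate
19 | 1-({[(2Z,6E,9R,10Z)-12-chloro-3,11-dimethyl-9-[(triethylsilyl)oxy]-7-{[(triisopropylsilyl)oxy]methyl}dodeca-2,6,10-trien-1-yl]oxy}methyl)-4-methoxybenzene | COc1ccc(COC/C=C(/C)CC/C=C(/CO[Si](C(C)C)(C(C)C)C(C)C)C[C@@H](O[Si](CC)(CC)CC)/C=C(/C)CCl)cc1 | intermediate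
20 | (2Z,6E,9R,10Z)-12-chloro-3,11-dimethyl-9-[(triethylsilyl)oxy]-7-{[(triisopropylsilyl)oxy]methyl}dodeca-2,6,10-trien-1-ol | OC/C=C(/C)CC/C=C(/CO[Si](C(C)C)(C(C)C)C(C)C)C[C@@H](O[Si](CC)(CC)CC)/C=C(/C)CCl | intermediate
21 | (3Z,5R,7E,11Z)-3,11-dimethyl-5-[(triethylsilyl)oxy]-7-{[(triisopropylsilyl)oxy]methyl}-1-oxacyclotrideca-3,7,11-triene | O1C/C=C(/C)CC/C=C(/CO[Si](C(C)C)(C(C)C)C(C)C)C[C@@H](O[Si](CC)(CC)CC)/C=C(/C)C1 | intermediate
22 | C1-lithiated ether, the 13-lithio derivative of 21 (not isolated) | [Li]C1/C=C(/C)CC/C=C(/CO[Si](C(C)C)(C(C)C)C(C)C)C[C@@H](O[Si](CC)(CC)CC)/C=C(/C)CO1 | intermediate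
23 | (1R,2Z,6E,9R,10R)-3-methyl-10-(prop-1-en-2-yl)-9-[(triethylsilyl)oxy]-7-{[(triisopropylsilyl)oxy]methyl}cyclodeca-2,6-dien-1-ol | O[C@@H]1/C=C(/C)CC/C=C(/CO[Si](C(C)C)(C(C)C)C(C)C)C[C@@H](O[Si](CC)(CC)CC)[C@@H]1C(C)=C | intermediate
24 | (1R,2Z,6E,9R,10S)-3-methyl-10-(prop-1-en-2-yl)-7-{[(triisopropylsilyl)oxy]methyl}cyclodeca-2,6-diene-1,9-diol | O[C@@H]1/C=C(/C)CC/C=C(/CO[Si](C(C)C)(C(C)C)C(C)C)C[C@@H](O)[C@@H]1C(C)=C | intermediate
25 | (1R,2Z,6E,9R,10S)-3-methyl-10-(prop-1-en-2-yl)-7-{[(triisopropylsilyl)oxy]methyl}cyclodeca-2,6-diene-1,9-diyl diacetate | CC(=O)O[C@@H]1/C=C(/C)CC/C=C(/CO[Si](C(C)C)(C(C)C)C(C)C)C[C@@H](OC(C)=O)[C@@H]1C(C)=C | intermediate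
26 | (1R,2Z,6E,9R,10S)-3-methyl-10-(propan-2-yl)-7-{[(triisopropylsilyl)oxy]methyl}cyclodeca-2,6-diene-1,9-diyl diacetate | CC(=O)O[C@@H]1/C=C(/C)CC/C=C(/CO[Si](C(C)C)(C(C)C)C(C)C)C[C@@H](OC(C)=O)[C@@H]1C(C)C | intermediate
27 | (1R,2Z,6E,9R,10S)-7-(hydroxymethyl)-3-methyl-10-(propan-2-yl)cyclodeca-2,6-diene-1,9-diyl diacetate | CC(=O)O[C@@H]1/C=C(/C)CC/C=C(/CO)C[C@@H](OC(C)=O)[C@@H]1C(C)C | intermediate
28 | (1R,2Z,6E,9R,10S)-7-formyl-3-methyl-10-(propan-2-yl)cyclodeca-2,6-diene-1,9-diyl diacetate | CC(=O)O[C@@H]1/C=C(/C)CC/C=C(/C=O)C[C@@H](OC(C)=O)[C@@H]1C(C)C | intermediate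
29 | (1E,5Z,7R,8S,9R)-7,9-bis(acetyloxy)-5-methyl-8-(propan-2-yl)cyclodeca-1,5-diene-1-carboxylic acid | CC(=O)O[C@@H]1/C=C(/C)CC/C=C(/C(=O)O)C[C@@H](OC(C)=O)[C@@H]1C(C)C | target

Total steps: 22. Longest linear sequence: 21 steps (from 1 through steps 1–3 and 5–22); the branch from 6 joins after one step.

## Least certain steps and fallbacks

Step 16 (key step). The most likely failure is proton removal at C12 instead of C1. Both methylenes are α-oxygenated and allylic, and the C9 silyloxy group acidifies the C12 side. A C12 carbanion would contract the ring onto C3 or expel the C9 silanolate by 1,4-elimination. A second possibility is poor facial selectivity at C10, which would give the diastereomer epimeric at both C1 and C10. The fallback replaces carbanion chemistry by an allylmetal addition and sets out from 20. MnO2 oxidation of the C1 alcohol would give (2Z,6E,9R,10Z)-12-chloro-3,11-dimethyl-9-[(triethylsilyl)oxy]-7-{[(triisopropylsilyl)oxy]methyl}dodeca-2,6,10-trienal F1. CrCl2 in THF at high dilution would convert the allylic chloride into an allylchromium species that adds through C10 to the C1 aldehyde (intramolecular Nozaki–Hiyama–Kishi allylation) and forms the same C1–C10 bond. Because such additions are normally anti-selective, the expected product is the C1 epimer of 23, (1S,2Z,6E,9R,10R)-3-methyl-10-(prop-1-en-2-yl)-9-[(triethylsilyl)oxy]-7-{[(triisopropylsilyl)oxy]methyl}cyclodeca-2,6-dien-1-ol F2. Mitsunobu inversion at C1 with 4-nitrobenzoic acid, PPh3 and diisopropyl azodicarboxylate would give the (1R)-4-nitrobenzoate F3. K2CO3 in MeOH would release 23, where the route is rejoined. The facial sense at C10 in this allylation would also have to be checked.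

Step 15. The most likely failure is intermolecular etherification competing with ring closure, together with loss of the Z allylic chloride, whose C12 can be attacked by the cis-disposed O9 to give a 2,5-dihydrofuran with loss of the silyl group. The fallback closes the other C–O bond and sets out from 18. Acetylation (Ac2O, pyridine) would give (2Z,4R,6E,10Z)-12-[(4-methoxybenzyl)oxy]-2,10-dimethyl-4-[(triethylsilyl)oxy]-6-{[(triisopropylsilyl)oxy]methyl}dodeca-2,6,10-trien-1-yl acetate F4. DDQ would free the C1 hydroxyl to give the hydroxy acetate F5. Corey–Kim chlorination would give the C1 chloride acetate F6. i-Bu2AlH at −78 °C would remove the acetate to give (2Z,4R,6E,10Z)-12-chloro-2,10-dimethyl-4-[(triethylsilyl)oxy]-6-{[(triisopropylsilyl)oxy]methyl}dodeca-2,6,10-trien-1-ol F7. EtMgBr in THF/HMPA at high dilution would close the O–C1 bond and return to 21. The electrophile is then the unhindered C1 allylic chloride, and a magnesium alkoxide is a poor partner for silyl transfer from O9.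

Step 5. The most likely failure is an E/Z mixture at C6=C7, because α-phosphono lactones often react with aliphatic aldehydes with modest selectivity, with self-condensation of the enolisable aldehyde as a minor risk. The fallback replaces phosphonate olefination by aldol addition and elimination and sets out from 6. Diethyl malonate and NaOEt in EtOH would open the epoxide and lactonise to ethyl (5R)-2-oxo-5-[(trityloxy)methyl]oxolane-3-carboxylate F8. Krapcho dealkoxycarbonylation (LiCl, wet DMSO, heat) would give (5R)-5-[(trityloxy)methyl]oxolan-2-one F9. Its lithium enolate (LiN(i-Pr)2, THF, −78 °C) would add to 5 to give the β-hydroxy lactone F10. MsCl and Et3N would give the mesylate F11, and DBU would eliminate it to 10; this E1cB elimination is under thermodynamic control and favours the E alkylidene lactone.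

Step 19. The most likely failure is slow reduction of the isopropenyl group, which sits between two acetoxy-bearing carbons, so that isomerisation to the isopropylidene olefin or partial reduction of a ring olefin competes. The fallback is a metal-free reduction at an earlier, less hindered stage and sets out from 23. Diimide, generated from 2-nitrobenzenesulfonohydrazide and Et3N, would reduce the isopropenyl group to give (1R,2Z,6E,9R,10R)-3-methyl-10-(propan-2-yl)-9-[(triethylsilyl)oxy]-7-{[(triisopropylsilyl)oxy]methyl}cyclodeca-2,6-dien-1-ol F12. PPTS in MeOH would give the isopropyl diol F13, and Ac2O, pyridine and DMAP would give 26.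

Step 10. The most likely failure is incomplete cleavage of the primary triethylsilyl ether or partial loss of the secondary one, because the window between the two rests only on steric differences. The fallback is stepwise and sets out from 14. HF·pyridine buffered with pyridine in THF at 0 °C would remove the primary silyl group to give (2R,4E,8Z)-10-[(4-methoxybenzyl)oxy]-8-methyl-2-[(triethylsilyl)oxy]-4-{[(triisopropylsilyl)oxy]methyl}deca-4,8-dien-1-ol F14. Dess–Martin periodinane with NaHCO3 would oxidise it to 15.

## Further compounds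

F1 | step 16 | (2Z,6E,9R,10Z)-12-chloro-3,11-dimethyl-9-[(triethylsilyl)oxy]-7-{[(triisopropylsilyl)oxy]methyl}dodeca-2,6,10-trienal | O=C/C=C(/C)CC/C=C(/CO[Si](C(C)C)(C(C)C)C(C)C)C[C@@H](O[Si](CC)(CC)CC)/C=C(/C)CCl
F2 | step 16 | (1S,2Z,6E,9R,10R)-3-methyl-10-(prop-1-en-2-yl)-9-[(triethylsilyl)oxy]-7-{[(triisopropylsilyl)oxy]methyl}cyclodeca-2,6-dien-1-ol | O[C@H]1/C=C(/C)CC/C=C(/CO[Si](C(C)C)(C(C)C)C(C)C)C[C@@H](O[Si](CC)(CC)CC)[C@@H]1C(C)=C
F3 | step 16 | (1R,2Z,6E,9R,10R)-3-methyl-10-(prop-1-en-2-yl)-9-[(triethylsilyl)oxy]-7-{[(triisopropylsilyl)oxy]methyl}cyclodeca-2,6-dien-1-yl 4-nitrobenzoate | O=C(O[C@@H]1/C=C(/C)CC/C=C(/CO[Si](C(C)C)(C(C)C)C(C)C)C[C@@H](O[Si](CC)(CC)CC)[C@@H]1C(C)=C)c1ccc(cc1)[N+](=O)[O-]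
F4 | step 15 | (2Z,4R,6E,10Z)-12-[(4-methoxybenzyl)oxy]-2,10-dimethyl-4-[(triethylsilyl)oxy]-6-{[(triisopropylsilyl)oxy]methyl}dodeca-2,6,10-trien-1-yl acetate | COc1ccc(COC/C=C(/C)CC/C=C(/CO[Si](C(C)C)(C(C)C)C(C)C)C[C@@H](O[Si](CC)(CC)CC)/C=C(/C)COC(C)=O)cc1
F5 | step 15 | (2Z,4R,6E,10Z)-12-hydroxy-2,10-dimethyl-4-[(triethylsilyl)oxy]-6-{[(triisopropylsilyl)oxy]methyl}dodeca-2,6,10-trien-1-yl acetate | OC/C=C(/C)CC/C=C(/CO[Si](C(C)C)(C(C)C)C(C)C)C[C@@H](O[Si](CC)(CC)CC)/C=C(/C)COC(C)=O
F6 | step 15 | (2Z,4R,6E,10Z)-12-chloro-2,10-dimethyl-4-[(triethylsilyl)oxy]-6-{[(triisopropylsilyl)oxy]methyl}dodeca-2,6,10-trien-1-yl acetate | ClC/C=C(/C)CC/C=C(/CO[Si](C(C)C)(C(C)C)C(C)C)C[C@@H](O[Si](CC)(CC)CC)/C=C(/C)COC(C)=O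
F7 | step 15 | (2Z,4R,6E,10Z)-12-chloro-2,10-dimethyl-4-[(triethylsilyl)oxy]-6-{[(triisopropylsilyl)oxy]methyl}dodeca-2,6,10-trien-1-ol | ClC/C=C(/C)CC/C=C(/CO[Si](C(C)C)(C(C)C)C(C)C)C[C@@H](O[Si](CC)(CC)CC)/C=C(/C)CO
F8 | step 5 | ethyl (5R)-2-oxo-5-[(trityloxy)methyl]oxolane-3-carboxylate (C3 epimers) | CCOC(=O)C1C[C@H](COC(c2ccccc2)(c2ccccc2)c2ccccc2)OC1=O
F9 | step 5 | (5R)-5-[(trityloxy)methyl]oxolan-2-one | O=C1CC[C@H](COC(c2ccccc2)(c2ccccc2)c2ccccc2)O1
F10 | step 5 | (5R)-3-{(4Z)-1-hydroxy-6-[(4-methoxybenzyl)oxy]-4-methylhex-4-en-1-yl}-5-[(trityloxy)methyl]oxolan-2-one (diastereomer mixture at the two new centres) | COc1ccc(COC/C=C(/C)CCC(O)C2C[C@H](COC(c3ccccc3)(c3ccccc3)c3ccccc3)OC2=O)cc1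
F11 | step 5 | (4Z)-6-[(4-methoxybenzyl)oxy]-4-methyl-1-{(5R)-2-oxo-5-[(trityloxy)methyl]oxolan-3-yl}hex-4-en-1-yl methanesulfonate | COc1ccc(COC/C=C(/C)CCC(OS(C)(=O)=O)C2C[C@H](COC(c3ccccc3)(c3ccccc3)c3ccccc3)OC2=O)cc1
F12 | step 19 | (1R,2Z,6E,9R,10R)-3-methyl-10-(propan-2-yl)-9-[(triethylsilyl)oxy]-7-{[(triisopropylsilyl)oxy]methyl}cyclodeca-2,6-dien-1-ol | O[C@@H]1/C=C(/C)CC/C=C(/CO[Si](C(C)C)(C(C)C)C(C)C)C[C@@H](O[Si](CC)(CC)CC)[C@@H]1C(C)C
F13 | step 19 | (1R,2Z,6E,9R,10S)-3-methyl-10-(propan-2-yl)-7-{[(triisopropylsilyl)oxy]methyl}cyclodeca-2,6-diene-1,9-diol | O[C@@H]1/C=C(/C)CC/C=C(/CO[Si](C(C)C)(C(C)C)C(C)C)C[C@@H](O)[C@@H]1C(C)C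
F14 | step 10 | (2R,4E,8Z)-10-[(4-methoxybenzyl)oxy]-8-methyl-2-[(triethylsilyl)oxy]-4-{[(triisopropylsilyl)oxy]methyl}deca-4,8-dien-1-ol | COc1ccc(COC/C=C(/C)CC/C=C(/CO[Si](C(C)C)(C(C)C)C(C)C)C[C@@H](O[Si](CC)(CC)CC)CO)cc1
A1 | alternative 1 | cis-1-vinyl-2-isopropenylcyclohexanol carrying the C1 and C9 tert-butyldimethylsilyl ethers and the C10 isopropyl group (isopropenyl drawn trans to the C1 oxygen) | C=C[C@@]1(O)C[C@@H](O[Si](C)(C)C(C)(C)C)[C@H](C(C)C)[C@H](O[Si](C)(C)C(C)(C)C)[C@H]1C(C)=C
A2 | alternative 1 | (Z)-cyclodec-5-enone with the C1, C9, C10 triad (C7 ketone) | CC(C)(C)[Si](C)(C)O[C@@H]1/C=C(/C)CCCC(=O)C[C@@H](O[Si](C)(C)C(C)(C)C)[C@@H]1C(C)C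
A3 | alternative 2 | cis-fused bicyclo[5.3.0]dec-2-ene with C1 tertiary alcohol, C7 tert-butyl ester, C6 mesylate, C9 silyl ether and C10 isopropyl | O[C@@]12C=C(C)CC[C@H](OS(C)(=O)=O)[C@]1(C(=O)OC(C)(C)C)C[C@@H](O[Si](C)(C)C(C)(C)C)[C@@H]2C(C)C
A4 | alternative 2 | ten-membered C1 enone with the C6=C7 tert-butyl enoate | O=C1/C=C(/C)CC/C=C(/C(=O)OC(C)(C)C)C[C@@H](O[Si](C)(C)C(C)(C)C)[C@@H]1C(C)C
A5 | alternative 3 | open-chain C9 aldehyde with C6 pinacol allylboronate, C7 exo-methylene (C8), C1 silyl ether and C10 isopropyl (C6 configuration assigned for a chair transition state) | O=C[C@H](C(C)C)[C@H](O[Si](C)(C)C(C)(C)C)/C=C(/C)CC[C@@H](B1OC(C)(C)C(C)(C)O1)C(=C)CO[Si](C(C)C)(C(C)C)C(C)C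
A6 | alternative 3 | ten-membered C9 alcohol with C1 silyl ether and C14 silyl ether | CC(C)(C)[Si](C)(C)O[C@@H]1/C=C(/C)CC/C=C(/CO[Si](C(C)C)(C(C)C)C(C)C)C[C@@H](O)[C@@H]1C(C)C
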